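Ring A of the chromene is a benzene with oxygen at C5, C7 and C8a, carbon at C4a and C6, and hydrogen at C8. The route builds it by disconnecting C5–C6, C7–C8 and C4a–C5. A Danheiser benzannulation joins the vinylketene released by visible-light Wolff rearrangement of a 6-diazoacetyl dihydropyranone (ring B preformed) to a triisopropylsiloxyalkyne that already bears the two-carbon aryl side chain. One operation should thus give a chromanone with a free C5 phenol, a silylated C7 oxygen and the C6 chain in place, so the three ring A oxygens are differentiated from the start. Methylation, chromene formation and side-chain oxidation complete the target.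

Key step: step 8

Remark: the target has no stereocentre, so the side-chain carbinol centre (step 5) and C4 of the chromanol (step 10) are carried as stereoisomer mixtures and erased later; the side-chain alcohol is masked as a triethylsilyl ether so that it can be freed without touching the aryl triisopropylsilyl ether.

Step 1
Reactants: 1 mesityl oxide; 2 diethyl oxalate
Product: 4 ethyl 2,2-dimethyl-4-oxo-3,4-dihydro-2H-pyran-6-carboxylate, via ethyl 6-methyl-2,4-dioxohept-5-enoate 3 (not isolated)
Conditions: NaOEt, EtOH, 0 °C → rt; then HCl (anhydrous), EtOH, 60 °C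
Reagents that add atoms: none
Why: Crossed Claisen condensation of the methyl ketone with the non-enolisable oxalate is driven by the stable diketonate, and acid then closes the enol oxygen onto the β,β-dimethyl enone (6-endo oxa-Michael addition), the long-established entry to this class of pyranone esters.

Step 2
Reactants: 4 ethyl 2,2-dimethyl-4-oxo-3,4-dihydro-2H-pyran-6-carboxylate
Product: 5 2,2-dimethyl-4-oxo-3,4-dihydro-2H-pyran-6-carboxylic acid
Conditions: LiOH·H2O, THF–H2O, 0 °C; then 2 M HCl to pH 1, rt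
Reagents that add atoms: lithium hydroxide, [Li+].[OH-]
Why: Saponification of the activated 2-alkoxyacrylate ester should be fast in the cold, and the acidic finish re-closes any material that opened by retro-oxa-Michael reaction.

Step 3
Reactants: 5 2,2-dimethyl-4-oxo-3,4-dihydro-2H-pyran-6-carboxylic acid
Product: 7 6-(diazoacetyl)-2,2-dimethyl-2,3-dihydro-4H-pyran-4-one, via acid chloride 6 (not isolated)
Conditions: (COCl)2, cat. DMF, CH2Cl2, 0 °C → rt, evaporate; then CH2N2 (excess), Et2O, 0 °C
Reagents that add atoms: diazomethane, C=[N+]=[N-]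
Why: Acylation of diazomethane by an acid chloride (first stage of the Arndt–Eistert sequence) is reliable here because the acid chloride has no α-hydrogen, and the excess diazomethane removes the HCl.

Step 4
Reactants: 8 4-hydroxybenzaldehyde; 9 prenyl bromide (1-bromo-3-methylbut-2-ene)
Product: 10 4-(3-methylbut-2-enyloxy)benzaldehyde
Conditions: K2CO3, acetone, reflux
Reagents that add atoms: none
Why: Williamson ether synthesis of an acidic phenol with a reactive allylic bromide.

Step 5
Reactants: 10 4-(3-methylbut-2-enyloxy)benzaldehyde; 11 propargyl bromide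
Product: 12 rac-1-[4-(3-methylbut-2-enyloxy)phenyl]but-3-yn-1-ol
Conditions: Zn dust, THF–sat. aq. NH4Cl, 0 °C → rt
Reagents that add atoms: none
Why: Barbier propargylation, in which the allenylzinc species adds through its γ-carbon (SE2′) to give the homopropargylic alcohol; the new carbinol centre forms as a racemate, which suffices because it is oxidised later.

Step 6
Reactants: 12 rac-1-[4-(3-methylbut-2-enyloxy)phenyl]but-3-yn-1-ol
Product: 13 rac-triethyl({1-[4-(3-methylbut-2-enyloxy)phenyl]but-3-yn-1-yl}oxy)silane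
Conditions: Et3SiCl, imidazole, CH2Cl2, 0 °C → rt
Reagents that add atoms: chlorotriethylsilane, CC[Si](Cl)(CC)CC
Why: Standard silylation of a secondary alcohol; the triethylsilyl group tolerates the organolithium and benzannulation steps but is later removable under buffered HF in the presence of an aryl triisopropylsilyl ether.

Step 7
Reactants: 13 rac-triethyl({1-[4-(3-methylbut-2-enyloxy)phenyl]but-3-yn-1-yl}oxy)silane
Product: 16 rac-4-[4-(3-methylbut-2-enyloxy)phenyl]-4-(triethylsilyloxy)but-1-yn-1-yl triisopropylsilyl ether, via lithium acetylide 14 (not isolated), via lithium ynolate 15 (not isolated)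
Conditions: n-BuLi, THF, −78 °C; t-BuOOLi (from t-BuOOH and LiN(SiMe3)2), THF, −78 → 0 °C; then i-Pr3SiOTf, −78 → 0 °C
Reagents that add atoms: tert-butyl hydroperoxide, CC(C)(C)OO; triisopropylsilyl trifluoromethanesulfonate, CC(C)[Si](OS(=O)(=O)C(F)(F)F)(C(C)C)C(C)C
Why: Julia-type oxidation of a lithium acetylide by lithium tert-butyl peroxide (attack on the peroxide oxygen with loss of tert-butoxide) gives the ynolate, and O-silylation with the bulky silyl triflate gives an isolable siloxyalkyne.

Step 8
Reactants: 7 6-(diazoacetyl)-2,2-dimethyl-2,3-dihydro-4H-pyran-4-one; 16 rac-4-[4-(3-methylbut-2-enyloxy)phenyl]-4-(triethylsilyloxy)but-1-yn-1-yl triisopropylsilyl ether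
Product: 21 rac-5-hydroxy-2,2-dimethyl-6-{2-[4-(3-methylbut-2-enyloxy)phenyl]-2-(triethylsilyloxy)ethyl}-7-(triisopropylsilyloxy)chroman-4-one, via vinylketene 17 (not isolated), via vinylcyclobutenone 18 (not isolated), via dienylketene 19 (not isolated), via cyclohexadienone 20 (not isolated)
Conditions: hν (LED, ca. 420 nm), degassed ClCH2CH2Cl, rt; then 80 °C (dark)
Reagents that add atoms: none
Why: Light of about 420 nm should be absorbed by the diazo ketone but not by the dihydropyranone enone, so 7 loses N2 with 1,2-shift of pyranone C6 (Wolff rearrangement) to give vinylketene 17. The electrophilic ketene carbon bonds to the nucleophilic β-carbon of ynol ether 16 and the ketene CH to the siloxy-bearing carbon, a polarity-controlled [2+2] cycloaddition that makes C5–C6 and C7–C8 in vinylcyclobutenone 18. At 80 °C reversible 4π electrocyclic opening gives dienylketene 19, whose 6π electrocyclisation forms C4a–C5 and so closes ring A at pyranone C5, the carbon alpha to the ring ketone (the oxygen-bearing pyranone C6 becomes C8a), and dienone 20 tautomerises to the phenol. The sequence is the photo-Wolff variant of the Danheiser benzannulation, established for α,β-unsaturated diazomethyl ketones with siloxyalkynes. No stereocentre is created, the sp3 centres of 18 and 20 being lost on aromatisation, and the side-chain carbinol centre is not touched. The step needs regioselective cycloaddition, secured by the donor oxygen of the ynol ether, and capture of 17 by the alkyne instead of by the product phenol, helped by the hydrogen bond of the C5 hydroxyl to the C4 ketone and by a small excess of 16.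

Step 9
Reactants: 21 rac-5-hydroxy-2,2-dimethyl-6-{2-[4-(3-methylbut-2-enyloxy)phenyl]-2-(triethylsilyloxy)ethyl}-7-(triisopropylsilyloxy)chroman-4-one
Product: 22 rac-5-methoxy-2,2-dimethyl-6-{2-[4-(3-methylbut-2-enyloxy)phenyl]-2-(triethylsilyloxy)ethyl}-7-(triisopropylsilyloxy)chroman-4-one
Conditions: NaH (1.1 equiv), MeI, DMF, 0 °C → rt
Reagents that add atoms: iodomethane, CI
Why: Williamson O-methylation of the chelated C5 phenoxide; one equivalent of base deprotonates only the phenol, and the meta-placed aryl silyl ether cannot migrate to it.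

Step 10
Reactants: 22 rac-5-methoxy-2,2-dimethyl-6-{2-[4-(3-methylbut-2-enyloxy)phenyl]-2-(triethylsilyloxy)ethyl}-7-(triisopropylsilyloxy)chroman-4-one
Product: 23 5-methoxy-2,2-dimethyl-6-{2-[4-(3-methylbut-2-enyloxy)phenyl]-2-(triethylsilyloxy)ethyl}-7-(triisopropylsilyloxy)chroman-4-ol (diastereomer mixture)
Conditions: NaBH4, THF–MeOH, 0 °C → rt
Reagents that add atoms: none
Why: Borohydride reduction of the only carbonyl group present; the new C4 carbinol centre forms without control and is removed in the next step.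

Step 11
Reactants: 23 5-methoxy-2,2-dimethyl-6-{2-[4-(3-methylbut-2-enyloxy)phenyl]-2-(triethylsilyloxy)ethyl}-7-(triisopropylsilyloxy)chroman-4-ol
Product: 25 rac-5-methoxy-2,2-dimethyl-6-{2-[4-(3-methylbut-2-enyloxy)phenyl]-2-(triethylsilyloxy)ethyl}-7-(triisopropylsilyloxy)-2H-chromene, via chromanyl mesylate 24 (not isolated)
Conditions: MsCl, Et3N, CH2Cl2, 0 °C → rt
Reagents that add atoms: none
Why: Dehydration by mesylation and elimination; the mesylate of this benzylic alcohol, flanked by three donor oxygens on ring A, should ionise and lose a C3 proton to the amine at room temperature, without acid that could disturb the silyl or prenyl ethers.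

Step 12
Reactants: 25 rac-5-methoxy-2,2-dimethyl-6-{2-[4-(3-methylbut-2-enyloxy)phenyl]-2-(triethylsilyloxy)ethyl}-7-(triisopropylsilyloxy)-2H-chromene
Product: 26 rac-2-[5-methoxy-2,2-dimethyl-7-(triisopropylsilyloxy)-2H-chromen-6-yl]-1-[4-(3-methylbut-2-enyloxy)phenyl]ethanol
Conditions: HF·pyridine, pyridine, THF, 0 °C
Reagents that add atoms: none
Why: Selective desilylation; buffered HF cleaves a secondary alkyl triethylsilyl ether much faster than a hindered aryl triisopropylsilyl ether and does not ionise the para-alkoxybenzylic carbinol.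

Step 13
Reactants: 26 rac-2-[5-methoxy-2,2-dimethyl-7-(triisopropylsilyloxy)-2H-chromen-6-yl]-1-[4-(3-methylbut-2-enyloxy)phenyl]ethanol
Product: 27 2-[5-methoxy-2,2-dimethyl-7-(triisopropylsilyloxy)-2H-chromen-6-yl]-1-[4-(3-methylbut-2-enyloxy)phenyl]ethanone
Conditions: Dess–Martin periodinane, CH2Cl2, 0 °C → rt
Reagents that add atoms: none
Why: Dess–Martin oxidation of a secondary benzylic alcohol under near-neutral conditions that leave the chromene and prenyl alkenes alone; the C7 oxygen stays silylated so that the ortho-hydroxybenzyl ketone cannot cyclise to a benzofuran.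

Step 14
Reactants: 27 2-[5-methoxy-2,2-dimethyl-7-(triisopropylsilyloxy)-2H-chromen-6-yl]-1-[4-(3-methylbut-2-enyloxy)phenyl]ethanone
Product: 28 1-[5-methoxy-2,2-dimethyl-7-(triisopropylsilyloxy)-2H-chromen-6-yl]-2-[4-(3-methylbut-2-enyloxy)phenyl]ethane-1,2-dione
Conditions: DABCO (cat.), air, DMF, 90 °C
Reagents that add atoms: dioxygen, O=O
Why: Amine-mediated aerobic oxidation of a deoxybenzoin to a benzil: the doubly activated methylene enolises, the enol traps O2 as the α-hydroperoxide, and Kornblum–DeLaMare-type loss of water gives the dione with no electrophilic oxidant present to attack the two alkenes.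

Step 15
Reactants: 28 1-[5-methoxy-2,2-dimethyl-7-(triisopropylsilyloxy)-2H-chromen-6-yl]-2-[4-(3-methylbut-2-enyloxy)phenyl]ethane-1,2-dione
Product: 29 ficucaricone C
Conditions: Bu4NF, AcOH, THF, 0 °C
Reagents that add atoms: none
Why: Fluoride cleavage of the aryl silyl ether, buffered with acetic acid so that the 1,2-dione is not exposed to free base.

Compound list
1 | mesityl oxide (4-methylpent-3-en-2-one) | CC(C)=CC(C)=O | starting material
2 | diethyl oxalate | CCOC(=O)C(=O)OCC | starting material
3 | ethyl 6-methyl-2,4-dioxohept-5-enoate | CCOC(=O)C(=O)CC(=O)C=C(C)C | intermediate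
4 | ethyl 2,2-dimethyl-4-oxo-3,4-dihydro-2H-pyran-6-carboxylate | CCOC(=O)C1=CC(=O)CC(C)(C)O1 | intermediate
5 | 2,2-dimethyl-4-oxo-3,4-dihydro-2H-pyran-6-carboxylic acid | OC(=O)C1=CC(=O)CC(C)(C)O1 | intermediate
6 | 2,2-dimethyl-4-oxo-3,4-dihydro-2H-pyran-6-carbonyl chloride | ClC(=O)C1=CC(=O)CC(C)(C)O1 | intermediate
7 | 6-(diazoacetyl)-2,2-dimethyl-2,3-dihydro-4H-pyran-4-one | CC1(C)CC(=O)C=C(O1)C(=O)C=[N+]=[N-] | intermediate
8 | 4-hydroxybenzaldehyde | O=Cc1ccc(O)cc1 | starting material
9 | prenyl bromide (1-bromo-3-methylbut-2-ene) | CC(C)=CCBr | starting material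
10 | 4-(3-methylbut-2-enyloxy)benzaldehyde | O=Cc1ccc(OCC=C(C)C)cc1 | intermediate
11 | propargyl bromide (3-bromoprop-1-yne) | C#CCBr | starting material
12 | rac-1-[4-(3-methylbut-2-enyloxy)phenyl]but-3-yn-1-ol | C#CCC(O)c1ccc(OCC=C(C)C)cc1 | intermediate
13 | rac-triethyl({1-[4-(3-methylbut-2-enyloxy)phenyl]but-3-yn-1-yl}oxy)silane | C#CCC(O[Si](CC)(CC)CC)c1ccc(OCC=C(C)C)cc1 | intermediate
14 | lithium acetylide of 13 (C-lithiated at the alkyne terminus) | [Li]C#CCC(O[Si](CC)(CC)CC)c1ccc(OCC=C(C)C)cc1 | intermediate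
15 | lithium rac-4-[4-(3-methylbut-2-enyloxy)phenyl]-4-(triethylsilyloxy)but-1-yn-1-olate (ynolate) | [Li]OC#CCC(O[Si](CC)(CC)CC)c1ccc(OCC=C(C)C)cc1 | intermediate
16 | rac-4-[4-(3-methylbut-2-enyloxy)phenyl]-4-(triethylsilyloxy)but-1-yn-1-yl triisopropylsilyl ether | CC(C)[Si](OC#CCC(O[Si](CC)(CC)CC)c1ccc(OCC=C(C)C)cc1)(C(C)C)C(C)C | intermediate
17 | 2,2-dimethyl-6-(2-oxoethenyl)-2,3-dihydro-4H-pyran-4-one (vinylketene) | CC1(C)CC(=O)C=C(O1)C=C=O | intermediate
18 | 4-(2,2-dimethyl-4-oxo-3,4-dihydro-2H-pyran-6-yl)-2-{2-[4-(3-methylbut-2-enyloxy)phenyl]-2-(triethylsilyloxy)ethyl}-3-(triisopropylsilyloxy)cyclobut-2-en-1-one (racemic diastereomer mixture) | CC1(C)CC(=O)C=C(O1)C1C(=O)C(CC(O[Si](CC)(CC)CC)c2ccc(OCC=C(C)C)cc2)=C1O[Si](C(C)C)(C(C)C)C(C)C | intermediate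
19 | rac-(3E)-4-(2,2-dimethyl-4-oxo-3,4-dihydro-2H-pyran-6-yl)-2-{2-[4-(3-methylbut-2-enyloxy)phenyl]-2-(triethylsilyloxy)ethyl}-3-(triisopropylsilyloxy)buta-1,3-dien-1-one (dienylketene, ketene cis to the pyranone) | O=C=C(CC(O[Si](CC)(CC)CC)c1ccc(OCC=C(C)C)cc1)/C(O[Si](C(C)C)(C(C)C)C(C)C)=C\C1=CC(=O)CC(C)(C)O1 | intermediate
20 | 2,2-dimethyl-6-{2-[4-(3-methylbut-2-enyloxy)phenyl]-2-(triethylsilyloxy)ethyl}-7-(triisopropylsilyloxy)-2,3-dihydro-4H-chromene-4,5(4aH)-dione (racemic diastereomer mixture) | CC1(C)CC(=O)C2C(=O)C(CC(O[Si](CC)(CC)CC)c3ccc(OCC=C(C)C)cc3)=C(O[Si](C(C)C)(C(C)C)C(C)C)C=C2O1 | intermediate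
21 | rac-5-hydroxy-2,2-dimethyl-6-{2-[4-(3-methylbut-2-enyloxy)phenyl]-2-(triethylsilyloxy)ethyl}-7-(triisopropylsilyloxy)chroman-4-one | CC1(C)CC(=O)c2c(O)c(CC(O[Si](CC)(CC)CC)c3ccc(OCC=C(C)C)cc3)c(O[Si](C(C)C)(C(C)C)C(C)C)cc2O1 | intermediate
22 | rac-5-methoxy-2,2-dimethyl-6-{2-[4-(3-methylbut-2-enyloxy)phenyl]-2-(triethylsilyloxy)ethyl}-7-(triisopropylsilyloxy)chroman-4-one | CC1(C)CC(=O)c2c(OC)c(CC(O[Si](CC)(CC)CC)c3ccc(OCC=C(C)C)cc3)c(O[Si](C(C)C)(C(C)C)C(C)C)cc2O1 | intermediate
23 | 5-methoxy-2,2-dimethyl-6-{2-[4-(3-methylbut-2-enyloxy)phenyl]-2-(triethylsilyloxy)ethyl}-7-(triisopropylsilyloxy)chroman-4-ol (racemic diastereomer mixture) | CC1(C)CC(O)c2c(OC)c(CC(O[Si](CC)(CC)CC)c3ccc(OCC=C(C)C)cc3)c(O[Si](C(C)C)(C(C)C)C(C)C)cc2O1 | intermediate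
24 | 4-methanesulfonate of 23 (racemic diastereomer mixture) | CC1(C)CC(OS(C)(=O)=O)c2c(OC)c(CC(O[Si](CC)(CC)CC)c3ccc(OCC=C(C)C)cc3)c(O[Si](C(C)C)(C(C)C)C(C)C)cc2O1 | intermediate
25 | rac-5-methoxy-2,2-dimethyl-6-{2-[4-(3-methylbut-2-enyloxy)phenyl]-2-(triethylsilyloxy)ethyl}-7-(triisopropylsilyloxy)-2H-chromene | CC1(C)C=Cc2c(OC)c(CC(O[Si](CC)(CC)CC)c3ccc(OCC=C(C)C)cc3)c(O[Si](C(C)C)(C(C)C)C(C)C)cc2O1 | intermediate
26 | rac-2-[5-methoxy-2,2-dimethyl-7-(triisopropylsilyloxy)-2H-chromen-6-yl]-1-[4-(3-methylbut-2-enyloxy)phenyl]ethanol | CC1(C)C=Cc2c(OC)c(CC(O)c3ccc(OCC=C(C)C)cc3)c(O[Si](C(C)C)(C(C)C)C(C)C)cc2O1 | intermediate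
27 | 2-[5-methoxy-2,2-dimethyl-7-(triisopropylsilyloxy)-2H-chromen-6-yl]-1-[4-(3-methylbut-2-enyloxy)phenyl]ethanone | CC1(C)C=Cc2c(OC)c(CC(=O)c3ccc(OCC=C(C)C)cc3)c(O[Si](C(C)C)(C(C)C)C(C)C)cc2O1 | intermediate
28 | 1-[5-methoxy-2,2-dimethyl-7-(triisopropylsilyloxy)-2H-chromen-6-yl]-2-[4-(3-methylbut-2-enyloxy)phenyl]ethane-1,2-dione | CC1(C)C=Cc2c(OC)c(C(=O)C(=O)c3ccc(OCC=C(C)C)cc3)c(O[Si](C(C)C)(C(C)C)C(C)C)cc2O1 | intermediate
29 | ficucaricone C, 1-(7-hydroxy-5-methoxy-2,2-dimethyl-2H-chromen-6-yl)-2-[4-(3-methylbut-2-enyloxy)phenyl]ethane-1,2-dione | COc1c2c(cc(O)c1C(=O)C(=O)c1ccc(OCC=C(C)C)cc1)OC(C)(C)C=C2 | target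

Total step count: 15
Longest linear sequence: 12 steps (steps 4–7, then 8–15, from 4-hydroxybenzaldehyde)

Steps most likely to fail

Step 8. The Wolff rearrangement may be inefficient if the excitation is shared with or quenched by the dihydropyranone enone, or the ketene may be lost to dimerisation or to acylation of the product phenol before the ynol ether captures it. The fallback generates the same vinylketene thermally and slowly, without light. It sets out from 7: a silver-catalysed Wolff rearrangement (PhCO2Ag, Et3N, dioxane–H2O), in which water traps the ketene at once, should give (2,2-dimethyl-4-oxo-3,4-dihydro-2H-pyran-6-yl)acetic acid F1. Oxalyl chloride should convert this into (2,2-dimethyl-4-oxo-3,4-dihydro-2H-pyran-6-yl)acetyl chloride F2. Slow addition of F2 to Et3N and 16 in toluene should dehydrochlorinate it at the activated methylene and release the ketene at low concentration. The fallback comes back to the route at vinylketene 17, which is carried through 18–20 to 21 by the same heating.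

Step 14. Enolisation of the hindered, electron-rich benzylic methylene may be too slow under amine catalysis, or the autoxidation may spread to the allylic positions of the prenyl and chromene units or cleave the dione. The fallback replaces the aerobic process by a stoichiometric enolate oxidation. It sets out from 27: KN(SiMe3)2 in THF at −78 °C followed by 2-(phenylsulfonyl)-3-phenyloxaziridine (Davis hydroxylation) should give rac-2-hydroxy-2-[5-methoxy-2,2-dimethyl-7-(triisopropylsilyloxy)-2H-chromen-6-yl]-1-[4-(3-methylbut-2-enyloxy)phenyl]ethanone F3. Dess–Martin oxidation of this benzoin should then give the dione, so the fallback comes back to the route at 28.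

Step 7. Oxygen transfer from the peroxide to the acetylide may be incomplete, or the ynol silyl ether may hydrolyse during isolation. The fallback reaches the same ynolate by Kowalski ester homologation instead of acetylide oxidation. It sets out from 10: a Reformatsky reaction with ethyl bromoacetate and Zn should give rac-ethyl 3-hydroxy-3-[4-(3-methylbut-2-enyloxy)phenyl]propanoate F4, and Et3SiCl with imidazole its silyl ether, rac-ethyl 3-[4-(3-methylbut-2-enyloxy)phenyl]-3-(triethylsilyloxy)propanoate F5. Addition of LiCHBr2 (from CH2Br2 and lithium 2,2,6,6-tetramethylpiperidide) at −78 °C and then LiN(SiMe3)2 should give, as its lithium enolate, rac-1,1-dibromo-4-[4-(3-methylbut-2-enyloxy)phenyl]-4-(triethylsilyloxy)butan-2-one F6. n-BuLi then triggers bromine–lithium exchange and 1,2-shift, so the fallback comes back to the route at lithium ynolate 15, which is silylated to 16 as in step 7.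

Further compounds
F1 | step 8 | (2,2-dimethyl-4-oxo-3,4-dihydro-2H-pyran-6-yl)acetic acid | CC1(C)CC(=O)C=C(O1)CC(=O)O
F2 | step 8 | (2,2-dimethyl-4-oxo-3,4-dihydro-2H-pyran-6-yl)acetyl chloride | CC1(C)CC(=O)C=C(O1)CC(=O)Cl
F3 | step 14 | rac-2-hydroxy-2-[5-methoxy-2,2-dimethyl-7-(triisopropylsilyloxy)-2H-chromen-6-yl]-1-[4-(3-methylbut-2-enyloxy)phenyl]ethanone | CC1(C)C=Cc2c(OC)c(C(O)C(=O)c3ccc(OCC=C(C)C)cc3)c(O[Si](C(C)C)(C(C)C)C(C)C)cc2O1
F4 | step 7 | rac-ethyl 3-hydroxy-3-[4-(3-methylbut-2-enyloxy)phenyl]propanoate | CCOC(=O)CC(O)c1ccc(OCC=C(C)C)cc1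
F5 | step 7 | rac-ethyl 3-[4-(3-methylbut-2-enyloxy)phenyl]-3-(triethylsilyloxy)propanoate | CCOC(=O)CC(O[Si](CC)(CC)CC)c1ccc(OCC=C(C)C)cc1
F6 | step 7 | rac-1,1-dibromo-4-[4-(3-methylbut-2-enyloxy)phenyl]-4-(triethylsilyloxy)butan-2-one | BrC(Br)C(=O)CC(O[Si](CC)(CC)CC)c1ccc(OCC=C(C)C)cc1
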